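Saturday's run is where I open the books, and the account I keep is the second end groups, the limiting reagent of that run. I read the runs as first end groups and second end groups making links, links and second end groups making over-reaction product, and links exchanging with the isomer. On that reading each first end group gone costs one second end group, and each over-reaction product costs one more.

| setting | Saturday's | Tuesday's | flask |
|---|---|---|---|
| first end groups | 20 mM (fed, over 3.0 min) | 20 mM (fed, over 3.0 min) | 20 mM (fed, over 3.0 min) |
| second end groups | 0.50 equiv | 2 equiv | 1.00 equiv |
| remark | run made earlier | run made earlier |  |
| time |  |  | 6.0 h |

| run | time / h | first end groups / % | links / % |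
|---|---|---|---|
| Saturday's | 0.500 | 68 | 15 |
| Saturday's | 0.667 | 63 | 13 |
| Saturday's | 1.00 | 58 | 11 |
| Saturday's | 1.50 | 60 | 8 |
| Saturday's | 2.50 | 57 | 9 |
| Saturday's | 4.00 | 59 | 10 |
| Saturday's | 6.00 | 58 | 13 |
| Tuesday's | 0.333 | 26 | 23 |
| Tuesday's | 1.00 | 11 | 7 |
| Tuesday's | 1.50 | 8 | 6 |
| Tuesday's | 2.50 | 2 | 4 |
| Tuesday's | 4.00 | 1 | 3 |
| Tuesday's | 5.00 | 0 | 3 |
| Tuesday's | 6.00 | 4 | 4 |

(readings scatter by 2 percentage points)

- what was read earlier has a scatter of 2 percentage points, one standard deviation
- the reaction counts as stopped when no species that holds the first end groups changes by six tenths of a point or more over the second half of the time

- which holds at 6.0 h: what has brought the reaction to rest, or that it has not come to rest (the second end groups has run out first / all of the first end groups has reacted / forward and back rates have come level / it is still moving)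
- part of the first end groups gone at 6.0 h
- the links standing at 6.0 h, as a percentage of the first end groups charged
- the isomer of the product standing at 6.0 h, as a percentage of the first end groups charged
- the over-reaction product standing at 6.0 h, as a percentage of the first end groups charged
- amount of links if the flask were left three thousand times as long, in percent of the first end groups charged

From 1.50 h on, Saturday's first end groups stay within the scatter and average 58.5%, so the first entry against the 0.50 equiv charged is 41.5% of the first end groups. The balance of the account, 8.50%, I book as over-reaction product, which leaves 33.0% standing as links plus isomer. Links average 10.0% over those readings, and I take their exchange with the isomer as being at balance. Saturday's readings therefore give 30.3% for the quantity I carry, the link share, the fraction c_L/(c_L + c_E) of links and isomer that stands as links.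

In the flask, with 1.00 equiv, closed books mean c_O equals c_A, and links plus isomer are the charge less twice c_A. The forecast says the second end groups has run out first, with conversion 71.5%, links 12.5%, isomer 30.5%, over-reaction product 28.5% and 12.5% of links after the long wait, on the grounds that links and isomer are “already equilibrated”. I accept its conversion as my open entry, which leaves 43.0% of links plus isomer. My share then gives 13.0% of links, where the forecast, reading the share as 0.29, has 12.5%.

The flask gives the second end groups has run out first: its second end groups stand at 0.396% of their charge after 3.00 h and 0% after 6.00 h. Conversion is 72.0%, links 12.2%, isomer 31.8%, over-reaction product 28.0%, and links after the long wait 12.2%.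

    links ⇌ isomer of the product (K = 2.60, k = 6.50 × 10⁻⁴ s⁻¹)
    second end groups + links → over-reaction product (k = 0.0610 M⁻¹ s⁻¹)
    first end groups + second end groups → links (k = 0.0470 M⁻¹ s⁻¹)

The relaxation half-life of links and isomer, 0.214 h, is shorter than the 6.0 h of the flask, and the flask's books close with 28.0% of first end groups left beside 28.0% of over-reaction product. My share on its 44.0% of links plus isomer gives 13.3% of links, beside the 12.2% found. The neighbouring flask, charged with 80 mM of first end groups at the same equivalents, ends with 0% of its second end groups, 32.1% of first end groups and 32.1% of over-reaction product. That leaves 35.8% for links plus isomer, on which my share gives 10.8%, and that neighbouring flask's links stand at 9.93%.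

The data were generated by integration for an exercise; the scatter is artificial.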